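# Proposed total synthesis of CNP0397160.1 by a convergent (4+3) cycloaddition

## Retrosynthetic overview

1. Target 30 ⇐ hydroxyl-directed hydrogenation of a C3=C3a cyclopentene ⇐ desilylation ⇐ Saegusa–Ito oxidation of silyl enol ether 27.
2. Key disconnection: the cycloheptenone is cut at C8–C8a and C4–C5 by a (4+3) cycloaddition that also joins the two halves: 2-silyloxydiene 16 (carrying the complete benzoxepine half) plus the cyclopentenyl 1,1-dimethylallyl cation from acetate 25.
3. Enabling feature: ring atoms C8–C7(=O)–C6(Me)=C5 are the hydrolysed, dehydrogenated form of a 2-silyloxy-1,3-diene, and C4(Me2)–C3a–C8a are an allyl unit whose central carbon C3a lies in the cyclopentane and can hold the charge left after both bonds form; the C1 silyloxy carbinol next to C8a is the controlling stereocentre.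
4. Diene 16 ⇐ Wittig methyl enone ⇐ ketone 9 ⇐ one epoxide-opening cascade of a Shi-derived diepoxide enol silane built from geranyl bromide; acetate 25 ⇐ (R)-linalool (ring-closing metathesis, directed epoxidation, cuprate opening).
5. Ring order: oxepane and cyclohexane together (step 5), cyclopentene (step 12), cycloheptene (step 19).

Key step: step 19

Remarks on the chemistry (assumptions):
- Locants. Benzoxepine half: O1, C2 (gem-dimethyl), C3 (secondary carbinol), C5a (methyl-bearing fusion carbon), C6 (side-chain carbon), C7 (tertiary carbinol), C9a (O-bearing fusion carbon). Hydroazulenone half: C1 (tertiary carbinol), C3a and C8a (ring fusion), C4 (gem-dimethyl), C5 (side-chain carbon), C6 (methyl-bearing carbon), C7 (carbonyl), C8 (CH2).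
- (R)-(−)-Linalool of high enantiomeric purity and ylide 14 are taken as commercial.
- C5 of cycloadduct 27 is expected as a mixture of epimers and is written without configuration; step 20 makes it sp2.
- The carbinol carbon of 24 and 25 is drawn as the expected major isomer; its configuration is lost on ionisation in step 19.

## Route

### Benzoxepine half and diene (steps 1–11)

Step 1
Reactants: 1 geranyl bromide; 2 dimethyl (2-oxopropyl)phosphonate
Product: 4 dimethyl [(5E)-6,10-dimethyl-2-oxoundeca-5,9-dien-1-yl]phosphonate, via phosphonate dianion 3 (not isolated)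
Conditions: NaH, THF, 0 °C; n-BuLi, 0 °C; then 1, 0 °C to rt; H2O quench
Reagents that add atoms: none
Why: The 1,3-dianion of a β-keto phosphonate is alkylated at its more basic terminal carbon, so the allylic bromide is displaced (SN2) at the former methyl group and the E-alkene of the geranyl unit is untouched.

Step 2
Reactants: 4 dimethyl [(5E)-6,10-dimethyl-2-oxoundeca-5,9-dien-1-yl]phosphonate; 5 3-(benzyloxy)propanal
Product: 6 (3E,8E)-1-(benzyloxy)-9,13-dimethyltetradeca-3,8,12-trien-5-one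
Conditions: Ba(OH)2·8H2O, THF/H2O (40:1), rt
Reagents that add atoms: none
Why: Horner–Wadsworth–Emmons olefination of a β-keto phosphonate under mild Ba(OH)2 conditions tolerates the base-sensitive β-alkoxy aldehyde and should give the E-enone.

Step 3
Reactants: 6 (3E,8E)-1-(benzyloxy)-9,13-dimethyltetradeca-3,8,12-trien-5-one
Product: 7 (4E)-7-(benzyloxy)-1-{(2R,3R)-3-[2-((2R)-3,3-dimethyloxiran-2-yl)ethyl]-3-methyloxiran-2-yl}hept-4-en-3-one
Conditions: D-fructose-derived Shi ketone (1,2:4,5-di-O-isopropylidene-β-D-erythro-2,3-hexodiulo-2,6-pyranose, 30 mol%), Oxone (2KHSO5·KHSO4·K2SO4), K2CO3, n-Bu4NHSO4, MeCN/dimethoxymethane/aq. Na2B4O7 buffer, 0 °C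
Reagents that add atoms: potassium peroxymonosulfate (active component of Oxone) [K+].[O-]S(=O)(=O)OO
Why: Shi epoxidation (chiral dioxirane) attacks only the two electron-rich trisubstituted alkenes, the enone being inert, and the catalyst-controlled spiro transition state should deliver oxygen to the same face of each, giving R-configured epoxide carbons throughout.

Step 4
Reactants: 7 diepoxy enone
Product: 8 triethyl{[(3Z)-7-(benzyloxy)-1-{(2R,3R)-3-[2-((2R)-3,3-dimethyloxiran-2-yl)ethyl]-3-methyloxiran-2-yl}hept-3-en-3-yl]oxy}silane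
Conditions: RhCl(PPh3)3 (1 mol%), Et3SiH, THF, 50 °C
Reagents that add atoms: triethylsilane CC[SiH](CC)CC
Why: Rhodium-catalysed 1,4-hydrosilylation of the enone through its s-cis conformer should give the regiodefined Z-silyl enol ether, which direct enolisation of a ketone with two α-CH2 groups could not provide, and leaves the epoxides alone.

Step 5
Reactants: 8 Z-triethylsilyl enol ether
Product: 9 (3R,5aR,6R,9aR)-6-[3-(benzyloxy)propyl]-2,2,5a-trimethyl-3-[(triethylsilyl)oxy]octahydro-1-benzoxepin-7(2H)-one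
Conditions: TESOTf (0.3 equiv), 2,6-di-tert-butyl-4-methylpyridine, CH2Cl2, −78 °C; Et3N quench
Reagents that add atoms: none
Why: In this silyl-triflate-initiated epoxide-opening cascade (oxacyclisation then carbacyclisation, a known reaction type for polyepoxide enol silanes), the silylated terminal epoxide is opened at its tertiary carbon by the internal epoxide oxygen and the enol silane attacks the tertiary carbon of the resulting epoxonium anti through a chair, so the trans-fused oxepane–cyclohexanone should form with C3 and C9a retained, C5a inverted and the C6 chain equatorial (Z-enol silane, also the thermodynamic epimer), the released silyl triflate carrying the chain.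

Step 6
Reactants: 9 bicyclic ketone
Product: 10 (3R,5aR,6R,7S,9aR)-6-[3-(benzyloxy)propyl]-2,2,5a,7-tetramethyl-3-[(triethylsilyl)oxy]decahydro-1-benzoxepin-7-ol
Conditions: MeLi, anhydrous CeCl3, THF, −78 °C; aqueous work-up
Reagents that add atoms: methyllithium [Li]C
Why: The organocerium reagent adds to the hindered, enolisable ketone without deprotonation, and the syn-axial C5a methyl forces equatorial approach, which should give the axial C7 hydroxyl and equatorial methyl.

Step 7
Reactants: 10 tertiary alcohol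
Product: 11 (3R,5aR,6R,7S,9aR)-6-[3-(benzyloxy)propyl]-2,2,5a,7-tetramethyl-3,7-bis[(triethylsilyl)oxy]decahydro-1-benzoxepine
Conditions: TESOTf, 2,6-lutidine, CH2Cl2, 0 °C to rt
Reagents that add atoms: triethylsilyl trifluoromethanesulfonate CC[Si](CC)(CC)OS(=O)(=O)C(F)(F)F
Why: Silyl triflate silylation protects the hindered tertiary alcohol, which would otherwise form a lactol with the aldehyde of step 9 and could ionise in step 19.

Step 8
Reactants: 11 bis-silyl ether
Product: 12 3-[(3R,5aR,6R,7S,9aR)-2,2,5a,7-tetramethyl-3,7-bis(triethylsilyloxy)decahydro-1-benzoxepin-6-yl]propan-1-ol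
Conditions: H2 (1 atm), Pd/C, EtOAc, rt
Reagents that add atoms: none
Why: Hydrogenolysis of the benzyl ether in a non-protic solvent frees the primary alcohol without cleaving the silyl ethers.

Step 9
Reactants: 12 primary alcohol
Product: 13 3-[(3R,5aR,6R,7S,9aR)-2,2,5a,7-tetramethyl-3,7-bis(triethylsilyloxy)decahydro-1-benzoxepin-6-yl]propanal
Conditions: Dess–Martin periodinane, NaHCO3, CH2Cl2, 0 °C to rt
Reagents that add atoms: none
Why: Buffered Dess–Martin oxidation should stop cleanly at the aldehyde, which has no epimerisable α-centre.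

Step 10
Reactants: 13 aldehyde; 14 3-(triphenyl-λ5-phosphanylidene)butan-2-one
Product: 15 (3E)-3-methyl-6-[(3R,5aR,6R,7S,9aR)-2,2,5a,7-tetramethyl-3,7-bis(triethylsilyloxy)decahydro-1-benzoxepin-6-yl]hex-3-en-2-one
Conditions: toluene, 90 °C
Reagents that add atoms: none
Why: Wittig reaction of the stabilised α-branched ylide should give the E-trisubstituted methyl enone.

Step 11
Reactants: 15 methyl enone
Product: 16 tert-butyl(dimethyl){[(3E)-3-methyl-6-[(3R,5aR,6R,7S,9aR)-2,2,5a,7-tetramethyl-3,7-bis(triethylsilyloxy)decahydro-1-benzoxepin-6-yl]hexa-1,3-dien-2-yl]oxy}silane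
Conditions: TBSOTf, Et3N, CH2Cl2, −78 to 0 °C
Reagents that add atoms: tert-butyldimethylsilyl trifluoromethanesulfonate CC(C)(C)[Si](C)(C)OS(=O)(=O)C(F)(F)F
Why: Soft enolisation removes the methyl ketone α'-proton and should give the cross-conjugated 2-silyloxy-1,3-diene with the E-alkene unchanged.

### Cyclopentenyl acetate (steps 12–18)

Step 12
Reactants: 17 (R)-(−)-linalool
Product: 18 (1R)-1-methylcyclopent-2-en-1-ol
Conditions: second-generation Grubbs catalyst (H2IMes)(PCy3)Cl2Ru=CHPh (1 mol%), CH2Cl2, 40 °C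
Reagents that add atoms: none
Why: Ring-closing metathesis expels 2-methylpropene and gives the cyclopentenol with the chiral-pool tertiary carbinol centre untouched.

Step 13
Reactants: 18 (1R)-1-methylcyclopent-2-en-1-ol
Product: 19 (1S,2R,5S)-2-methyl-6-oxabicyclo[3.1.0]hexan-2-ol
Conditions: VO(acac)2 (2 mol%), t-BuOOH, CH2Cl2, 0 °C to rt
Reagents that add atoms: tert-butyl hydroperoxide CC(C)(C)OO
Why: Vanadium-catalysed hydroxyl-directed epoxidation delivers oxygen syn to the tertiary hydroxyl, so the cis-epoxy alcohol should form.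

Step 14
Reactants: 19 cis-epoxy alcohol
Product: 20 (1R,2S,3S)-1-methyl-3-(prop-1-en-2-yl)cyclopentane-1,2-diol
Conditions: CH2=C(CH3)MgBr (3 equiv), CuI (10 mol%), THF, −30 to 0 °C; aqueous work-up
Reagents that add atoms: isopropenylmagnesium bromide CC(=C)[Mg]Br
Why: Copper-catalysed Grignard opening of the epoxide should occur anti at the carbon remote from the quaternary carbinol, installing the isopropenyl group (the future gem-dimethyl carbon) and leaving a cis-1,2-diol.

Step 15
Reactants: 20 diol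
Product: 22 (2R)-2-hydroxy-2-methyl-5-(propan-2-ylidene)cyclopentan-1-one, via isopropenyl ketone 21 (not isolated)
Conditions: IBX, DMSO, rt; then DBU (0.3 equiv), CH2Cl2, rt
Reagents that add atoms: none
Why: IBX oxidises the secondary alcohol of a 1,2-diol to the α-hydroxy ketone without C–C cleavage, and base then moves the β,γ-double bond into conjugation as the tetrasubstituted isopropylidene ketone.

Step 16
Reactants: 22 hydroxy enone
Product: 23 (2R)-2-{[tert-butyl(dimethyl)silyl]oxy}-2-methyl-5-(propan-2-ylidene)cyclopentan-1-one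
Conditions: TBSOTf, 2,6-lutidine, CH2Cl2, −78 to 0 °C
Reagents that add atoms: tert-butyldimethylsilyl trifluoromethanesulfonate CC(C)(C)[Si](C)(C)OS(=O)(=O)C(F)(F)F
Why: Silyl triflate silylation of the tertiary α-hydroxyl installs the bulky group that is to shield one face of the allyl cation.

Step 17
Reactants: 23 silyloxy enone
Product: 24 (1S,2R)-2-{[tert-butyl(dimethyl)silyl]oxy}-2-methyl-5-(propan-2-ylidene)cyclopentan-1-ol
Conditions: NaBH4, CeCl3·7H2O, MeOH, −40 °C
Reagents that add atoms: none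
Why: Luche reduction should give clean 1,2-reduction of the hindered enone, hydride arriving anti to the silyloxy group so that the new hydroxyl is cis to it.

Step 18
Reactants: 24 allylic alcohol
Product: 25 (1S,2R)-2-{[tert-butyl(dimethyl)silyl]oxy}-2-methyl-5-(propan-2-ylidene)cyclopentyl acetate
Conditions: Ac2O, Et3N, DMAP (cat.), CH2Cl2, 0 °C
Reagents that add atoms: acetic anhydride CC(=O)OC(C)=O
Why: Acylation turns the allylic alcohol into a leaving group that a silyl triflate can ionise at low temperature.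

### Key step and endgame (steps 19–22)

Step 19
Reactants: 16 2-silyloxydiene; 25 allylic acetate
Product: 27 tert-butyl[((1R,8aR)-1-{[tert-butyl(dimethyl)silyl]oxy}-1,4,4,6-tetramethyl-5-{2-[(3R,5aR,6R,7S,9aR)-2,2,5a,7-tetramethyl-3,7-bis(triethylsilyloxy)decahydro-1-benzoxepin-6-yl]ethyl}-1,2,4,5,8,8a-hexahydroazulen-7-yl)oxy]dimethylsilane, via allyl cation 26 (not isolated)
Conditions: TMSOTf (1.1 equiv), 2,6-di-tert-butyl-4-methylpyridine (2 equiv), CH2Cl2, −78 to −40 °C; Et3N quench
Reagents that add atoms: none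
Why: Proposed new method: TMSOTf ionises acetate 25 to the 1,1-dimethylallyl cation 26, the terminal CH2 of diene 16 adds to its ring CH terminus (C8–C8a bond) to give an O-silyl oxocarbenium (silyloxyallyl) cation, the tetrasubstituted isopropylidene bond then attacks the distal carbon of that cation (C4–C5 bond), and the hindered pyridine removes a ring CH2 proton from the resulting tertiary C3a cation; the closest known reaction types are (4+3) cycloadditions of allyl cations with 1,3-dienes, including heteroaryl-carbinyl cations that give 5-7-fused rings through the exocyclic carbon and the adjacent ring carbon, and the Mukaiyama-type SN1 allylation of silyl enol ethers. The cycloheptene is the only ring closed, in a stepwise (4+3) mode whose second bond is a 7-endo-trig cation–olefin closure that creates the quaternary gem-dimethyl carbon. C8a is set by attack on the planar cation anti to the OTBS group on C1 (the departing acetate lies on that same face), which places the new CH2 cis to the C1 methyl as the target requires, while C5 forms as an inconsequential mixture. The step needs regioselectivity (diene CH2 to the ring terminus and not to CMe2), which the higher nucleophilicity of the enol ether terminus, the lower substitution of the ring terminus and the position of the leaving group in the ion pair should secure. It also needs ring closure to outrun desilylation of the oxocarbenium ion, for which the robust TBS enol ether and low temperature are chosen, and proton loss from the accessible C3 methylene in preference to the ring-fusion C8a–H, which the hindered base should favour.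

Step 20
Reactants: 27 cycloadduct (silyl enol ether)
Product: 28 (1R,8aR)-1-{[tert-butyl(dimethyl)silyl]oxy}-1,4,4,6-tetramethyl-5-{2-[(3R,5aR,6R,7S,9aR)-2,2,5a,7-tetramethyl-3,7-bis(triethylsilyloxy)decahydro-1-benzoxepin-6-yl]ethyl}-2,4,8,8a-tetrahydroazulen-7(1H)-one
Conditions: Pd(OAc)2 (1.2 equiv), MeCN/CH2Cl2, 40 °C
Reagents that add atoms: none
Why: In this Saegusa–Ito oxidation, palladation of the silyl enol ether at C6 and β-hydride elimination of the C5 hydrogen should give the conjugated tetrasubstituted enone and remove the undefined C5 centre.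

Step 21
Reactants: 28 protected enone
Product: 29 (1R,8aR)-5-{2-[(3R,5aR,6R,7S,9aR)-3,7-dihydroxy-2,2,5a,7-tetramethyldecahydro-1-benzoxepin-6-yl]ethyl}-1-hydroxy-1,4,4,6-tetramethyl-2,4,8,8a-tetrahydroazulen-7(1H)-one
Conditions: HF·pyridine, pyridine, THF, 0 °C to rt
Reagents that add atoms: none
Why: Buffered fluoride cleaves the two triethylsilyl ethers and the tertiary tert-butyldimethylsilyl ether without dehydrating the tertiary alcohols.

Step 22
Reactants: 29 triol
Product: 30 (1R,3aR,8aR)-5-{2-[(3R,5aR,6R,7S,9aR)-3,7-dihydroxy-2,2,5a,7-tetramethyldecahydro-1-benzoxepin-6-yl]ethyl}-1-hydroxy-1,4,4,6-tetramethyl-2,3,3a,4,8,8a-hexahydroazulen-7(1H)-one (target)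
Conditions: H2 (1 atm), [Ir(cod)(PCy3)(py)]PF6 (5 mol%), CH2Cl2, rt
Reagents that add atoms: none
Why: In this hydroxyl-directed hydrogenation the homoallylic C1 hydroxyl binds the cationic iridium catalyst and delivers hydrogen to the trisubstituted C3=C3a bond from its own face, which should set H-3a cis to H-8a and to the hydroxyl (cis ring fusion) while the tetrasubstituted enone is left alone.

## Compound list

1 | geranyl bromide, (2E)-1-bromo-3,7-dimethylocta-2,6-diene | CC(C)=CCC/C(C)=C/CBr | starting material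
2 | dimethyl (2-oxopropyl)phosphonate | CC(=O)CP(=O)(OC)OC | starting material
3 | sodium lithium 1,3-dianion of 2 | [Na+].[Li+].[CH2-]C(=O)[CH-]P(=O)(OC)OC | intermediate (not isolated)
4 | dimethyl [(5E)-6,10-dimethyl-2-oxoundeca-5,9-dien-1-yl]phosphonate | CC(C)=CCC/C(C)=C/CCC(=O)CP(=O)(OC)OC | intermediate
5 | 3-(benzyloxy)propanal | O=CCCOCc1ccccc1 | starting material
6 | (3E,8E)-1-(benzyloxy)-9,13-dimethyltetradeca-3,8,12-trien-5-one | CC(C)=CCC/C(C)=C/CCC(=O)/C=C/CCOCc1ccccc1 | intermediate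
7 | (4E)-7-(benzyloxy)-1-{(2R,3R)-3-[2-((2R)-3,3-dimethyloxiran-2-yl)ethyl]-3-methyloxiran-2-yl}hept-4-en-3-one | CC1(C)O[C@@H]1CC[C@@]1(C)O[C@@H]1CCC(=O)/C=C/CCOCc1ccccc1 | intermediate
8 | triethyl{[(3Z)-7-(benzyloxy)-1-{(2R,3R)-3-[2-((2R)-3,3-dimethyloxiran-2-yl)ethyl]-3-methyloxiran-2-yl}hept-3-en-3-yl]oxy}silane | CC1(C)O[C@@H]1CC[C@@]1(C)O[C@@H]1CC/C(O[Si](CC)(CC)CC)=C/CCCOCc1ccccc1 | intermediate
9 | (3R,5aR,6R,9aR)-6-[3-(benzyloxy)propyl]-2,2,5a-trimethyl-3-[(triethylsilyl)oxy]octahydro-1-benzoxepin-7(2H)-one | c1ccccc1COCCC[C@@H]1[C@@]2(C)CC[C@@H](O[Si](CC)(CC)CC)C(C)(C)O[C@@H]2CCC1=O | intermediate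
10 | (3R,5aR,6R,7S,9aR)-6-[3-(benzyloxy)propyl]-2,2,5a,7-tetramethyl-3-[(triethylsilyl)oxy]decahydro-1-benzoxepin-7-ol | c1ccccc1COCCC[C@@H]1[C@@]2(C)CC[C@@H](O[Si](CC)(CC)CC)C(C)(C)O[C@@H]2CC[C@]1(C)O | intermediate
11 | (3R,5aR,6R,7S,9aR)-6-[3-(benzyloxy)propyl]-2,2,5a,7-tetramethyl-3,7-bis[(triethylsilyl)oxy]decahydro-1-benzoxepine | c1ccccc1COCCC[C@@H]1[C@@]2(C)CC[C@@H](O[Si](CC)(CC)CC)C(C)(C)O[C@@H]2CC[C@]1(C)O[Si](CC)(CC)CC | intermediate
12 | 3-[(3R,5aR,6R,7S,9aR)-2,2,5a,7-tetramethyl-3,7-bis(triethylsilyloxy)decahydro-1-benzoxepin-6-yl]propan-1-ol | OCCC[C@@H]1[C@@]2(C)CC[C@@H](O[Si](CC)(CC)CC)C(C)(C)O[C@@H]2CC[C@]1(C)O[Si](CC)(CC)CC | intermediate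
13 | 3-[(3R,5aR,6R,7S,9aR)-2,2,5a,7-tetramethyl-3,7-bis(triethylsilyloxy)decahydro-1-benzoxepin-6-yl]propanal | O=CCC[C@@H]1[C@@]2(C)CC[C@@H](O[Si](CC)(CC)CC)C(C)(C)O[C@@H]2CC[C@]1(C)O[Si](CC)(CC)CC | intermediate
14 | 3-(triphenyl-λ5-phosphanylidene)butan-2-one | CC(=O)C(C)=P(c1ccccc1)(c1ccccc1)c1ccccc1 | starting material
15 | (3E)-3-methyl-6-[(3R,5aR,6R,7S,9aR)-2,2,5a,7-tetramethyl-3,7-bis(triethylsilyloxy)decahydro-1-benzoxepin-6-yl]hex-3-en-2-one | CC(=O)/C(C)=C/CC[C@@H]1[C@@]2(C)CC[C@@H](O[Si](CC)(CC)CC)C(C)(C)O[C@@H]2CC[C@]1(C)O[Si](CC)(CC)CC | intermediate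
16 | tert-butyl(dimethyl){[(3E)-3-methyl-6-[(3R,5aR,6R,7S,9aR)-2,2,5a,7-tetramethyl-3,7-bis(triethylsilyloxy)decahydro-1-benzoxepin-6-yl]hexa-1,3-dien-2-yl]oxy}silane | C=C(O[Si](C)(C)C(C)(C)C)/C(C)=C/CC[C@@H]1[C@@]2(C)CC[C@@H](O[Si](CC)(CC)CC)C(C)(C)O[C@@H]2CC[C@]1(C)O[Si](CC)(CC)CC | intermediate
17 | (R)-(−)-linalool, (3R)-3,7-dimethylocta-1,6-dien-3-ol | C=C[C@](C)(O)CCC=C(C)C | starting material
18 | (1R)-1-methylcyclopent-2-en-1-ol | C[C@@]1(O)CCC=C1 | intermediate
19 | (1S,2R,5S)-2-methyl-6-oxabicyclo[3.1.0]hexan-2-ol | C[C@@]1(O)CC[C@@H]2O[C@H]12 | intermediate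
20 | (1R,2S,3S)-1-methyl-3-(prop-1-en-2-yl)cyclopentane-1,2-diol | C[C@@]1(O)CC[C@@H](C(C)=C)[C@@H]1O | intermediate
21 | (2R,5S)-2-hydroxy-2-methyl-5-(prop-1-en-2-yl)cyclopentan-1-one | C[C@@]1(O)CC[C@@H](C(C)=C)C1=O | intermediate (not isolated)
22 | (2R)-2-hydroxy-2-methyl-5-(propan-2-ylidene)cyclopentan-1-one | C[C@@]1(O)CCC(=C(C)C)C1=O | intermediate
23 | (2R)-2-{[tert-butyl(dimethyl)silyl]oxy}-2-methyl-5-(propan-2-ylidene)cyclopentan-1-one | C[C@@]1(O[Si](C)(C)C(C)(C)C)CCC(=C(C)C)C1=O | intermediate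
24 | (1S,2R)-2-{[tert-butyl(dimethyl)silyl]oxy}-2-methyl-5-(propan-2-ylidene)cyclopentan-1-ol | C[C@@]1(O[Si](C)(C)C(C)(C)C)CCC(=C(C)C)[C@@H]1O | intermediate
25 | (1S,2R)-2-{[tert-butyl(dimethyl)silyl]oxy}-2-methyl-5-(propan-2-ylidene)cyclopentyl acetate | C[C@@]1(O[Si](C)(C)C(C)(C)C)CCC(=C(C)C)[C@@H]1OC(C)=O | intermediate
26 | 2-[(3R)-3-{[tert-butyl(dimethyl)silyl]oxy}-3-methylcyclopent-1-en-1-yl]propan-2-ylium trifluoromethanesulfonate (allyl cation) | C[C@@]1(O[Si](C)(C)C(C)(C)C)CCC(=C1)[C+](C)C.[O-]S(=O)(=O)C(F)(F)F | intermediate (not isolated)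
27 | tert-butyl[((1R,8aR)-1-{[tert-butyl(dimethyl)silyl]oxy}-1,4,4,6-tetramethyl-5-{2-[(3R,5aR,6R,7S,9aR)-2,2,5a,7-tetramethyl-3,7-bis(triethylsilyloxy)decahydro-1-benzoxepin-6-yl]ethyl}-1,2,4,5,8,8a-hexahydroazulen-7-yl)oxy]dimethylsilane (C5 epimers) | CC1=C(O[Si](C)(C)C(C)(C)C)C[C@@H]2C(=CC[C@@]2(C)O[Si](C)(C)C(C)(C)C)C(C)(C)C1CC[C@@H]1[C@@]2(C)CC[C@@H](O[Si](CC)(CC)CC)C(C)(C)O[C@@H]2CC[C@]1(C)O[Si](CC)(CC)CC | intermediate
28 | (1R,8aR)-1-{[tert-butyl(dimethyl)silyl]oxy}-1,4,4,6-tetramethyl-5-{2-[(3R,5aR,6R,7S,9aR)-2,2,5a,7-tetramethyl-3,7-bis(triethylsilyloxy)decahydro-1-benzoxepin-6-yl]ethyl}-2,4,8,8a-tetrahydroazulen-7(1H)-one | CC1=C(CC[C@@H]2[C@@]3(C)CC[C@@H](O[Si](CC)(CC)CC)C(C)(C)O[C@@H]3CC[C@]2(C)O[Si](CC)(CC)CC)C(C)(C)C2=CC[C@@](C)(O[Si](C)(C)C(C)(C)C)[C@@H]2CC1=O | intermediate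
29 | (1R,8aR)-5-{2-[(3R,5aR,6R,7S,9aR)-3,7-dihydroxy-2,2,5a,7-tetramethyldecahydro-1-benzoxepin-6-yl]ethyl}-1-hydroxy-1,4,4,6-tetramethyl-2,4,8,8a-tetrahydroazulen-7(1H)-one | CC1=C(CC[C@@H]2[C@@]3(C)CC[C@@H](O)C(C)(C)O[C@@H]3CC[C@]2(C)O)C(C)(C)C2=CC[C@@](C)(O)[C@@H]2CC1=O | intermediate
30 | (1R,3aR,8aR)-5-{2-[(3R,5aR,6R,7S,9aR)-3,7-dihydroxy-2,2,5a,7-tetramethyldecahydro-1-benzoxepin-6-yl]ethyl}-1-hydroxy-1,4,4,6-tetramethyl-2,3,3a,4,8,8a-hexahydroazulen-7(1H)-one | CC1=C(CC[C@@H]2[C@@]3(C)CC[C@@H](O)C(C)(C)O[C@@H]3CC[C@]2(C)O)C(C)(C)[C@@H]2CC[C@@](C)(O)[C@@H]2CC1=O | target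

## Step count and risk assessment

Total step count: 22. Longest linear sequence: 15 steps (steps 1–11, then 19–22); the cyclopentenyl branch is 7 steps (12–18).

Steps most likely to fail:

1. Step 19 (proposed new method).
   - What may go wrong: desilylation of the first-formed oxocarbenium ion before the second C–C bond forms, so that only open-chain alkylation occurs; attack of the diene at the CMe2 terminus; semipinacol methyl shift or proton loss of the allyl cation; proton loss toward C8a instead of C3.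
   - Fallback (known reactions, the two bonds made separately): it sets out from 16 and 25 and returns at 28. ZnCl2 in CH2Cl2 at −40 °C is used to stop at the Mukaiyama-type SN1 allylation of the silyl dienol ether, which should give the open-chain enone F1 with C8a already set anti to the silyloxy group. Me2AlCl (CH2Cl2, −78 to 0 °C) then promotes an intramolecular ene reaction in which the enone is the enophile and the isopropylidene group the ene, closing the seven-membered ring, forming the gem-dimethyl quaternary carbon and placing the double bond in the cyclopentene, to give the cyclised ketone F2. TMSCl, NaI and Et3N in MeCN should give the thermodynamic tetrasubstituted trimethylsilyl enol ether F3, and Saegusa–Ito oxidation with Pd(OAc)2 leads to 28.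

2. Step 5.
   - What may go wrong: attack of the enol silane on the internal epoxide before the oxepane has formed, protodesilylation of the enol silane, or 6-exo instead of 7-endo oxacyclisation.
   - Fallback (a stabilised terminating nucleophile, side chain attached after ring formation): it sets out from 4 and returns at 9. Shi epoxidation of keto phosphonate 4 should give the diepoxy keto phosphonate F4, and TESOTf with Et3N the only possible conjugated triethylsilyl enol ether F5. The silyl triflate cascade, now terminated by this unhindered 1,3-dicarbonyl-type nucleophile, should give the bicyclic keto phosphonate F6. Horner–Wadsworth–Emmons reaction of F6 with aldehyde 5 (NaH, THF) attaches the side chain as the alkylidene ketone F7, and conjugate reduction with [(Ph3P)CuH]6 followed by equilibration with DBU should give 9.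

3. Step 20.
   - What may go wrong: β-hydride elimination toward the C6 methyl group, giving the exocyclic enone, or slow palladation of the hindered tetrasubstituted enol ether.
   - Fallback (halogenation–elimination instead of palladium): it sets out from 27 and returns at 28. N-Bromosuccinimide in THF at −78 °C should convert the silyl enol ether into the tertiary α-bromo ketone F8, and Li2CO3/LiBr in DMF at 110 °C eliminates HBr under equilibrating conditions to the endocyclic enone 28.

Further compounds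
F1 | step 19 | (3E)-1-[(1R,5R)-5-{[tert-butyl(dimethyl)silyl]oxy}-5-methyl-2-(propan-2-ylidene)cyclopentyl]-3-methyl-6-[(3R,5aR,6R,7S,9aR)-2,2,5a,7-tetramethyl-3,7-bis(triethylsilyloxy)decahydro-1-benzoxepin-6-yl]hex-3-en-2-one (open-chain enone) | O=C(C[C@@H]1C(=C(C)C)CC[C@@]1(C)O[Si](C)(C)C(C)(C)C)/C(C)=C/CC[C@@H]1[C@@]2(C)CC[C@@H](O[Si](CC)(CC)CC)C(C)(C)O[C@@H]2CC[C@]1(C)O[Si](CC)(CC)CC
F2 | step 19 | (1R,8aR)-1-{[tert-butyl(dimethyl)silyl]oxy}-1,4,4,6-tetramethyl-5-{2-[(3R,5aR,6R,7S,9aR)-2,2,5a,7-tetramethyl-3,7-bis(triethylsilyloxy)decahydro-1-benzoxepin-6-yl]ethyl}-2,4,5,6,8,8a-hexahydroazulen-7(1H)-one (cyclised ketone, C5 and C6 epimers) | CC1C(CC[C@@H]2[C@@]3(C)CC[C@@H](O[Si](CC)(CC)CC)C(C)(C)O[C@@H]3CC[C@]2(C)O[Si](CC)(CC)CC)C(C)(C)C2=CC[C@@](C)(O[Si](C)(C)C(C)(C)C)[C@@H]2CC1=O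
F3 | step 19 | trimethylsilyl enol ether analogue of 27 (C5 epimers) | CC1=C(O[Si](C)(C)C)C[C@@H]2C(=CC[C@@]2(C)O[Si](C)(C)C(C)(C)C)C(C)(C)C1CC[C@@H]1[C@@]2(C)CC[C@@H](O[Si](CC)(CC)CC)C(C)(C)O[C@@H]2CC[C@]1(C)O[Si](CC)(CC)CC
F4 | step 5 | dimethyl (4-{(2R,3R)-3-[2-((2R)-3,3-dimethyloxiran-2-yl)ethyl]-3-methyloxiran-2-yl}-2-oxobutyl)phosphonate | CC1(C)O[C@@H]1CC[C@@]1(C)O[C@@H]1CCC(=O)CP(=O)(OC)OC
F5 | step 5 | triethylsilyl enol ether of F4 (alkene geometry not assigned) | CC1(C)O[C@@H]1CC[C@@]1(C)O[C@@H]1CCC(O[Si](CC)(CC)CC)=CP(=O)(OC)OC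
F6 | step 5 | dimethyl [(3R,5aS,6R,9aR)-2,2,5a-trimethyl-7-oxo-3-(triethylsilyloxy)decahydro-1-benzoxepin-6-yl]phosphonate | COP(=O)(OC)[C@@H]1[C@@]2(C)CC[C@@H](O[Si](CC)(CC)CC)C(C)(C)O[C@@H]2CCC1=O
F7 | step 5 | (3R,5aR,9aR)-6-[3-(benzyloxy)propylidene]-2,2,5a-trimethyl-3-(triethylsilyloxy)octahydro-1-benzoxepin-7(2H)-one (alkene geometry not assigned) | c1ccccc1COCCC=C1[C@@]2(C)CC[C@@H](O[Si](CC)(CC)CC)C(C)(C)O[C@@H]2CCC1=O
F8 | step 20 | (1R,8aR)-6-bromo-1-{[tert-butyl(dimethyl)silyl]oxy}-1,4,4,6-tetramethyl-5-{2-[(3R,5aR,6R,7S,9aR)-2,2,5a,7-tetramethyl-3,7-bis(triethylsilyloxy)decahydro-1-benzoxepin-6-yl]ethyl}-2,4,5,6,8,8a-hexahydroazulen-7(1H)-one (C5 and C6 epimers) | CC1(Br)C(CC[C@@H]2[C@@]3(C)CC[C@@H](O[Si](CC)(CC)CC)C(C)(C)O[C@@H]3CC[C@]2(C)O[Si](CC)(CC)CC)C(C)(C)C2=CC[C@@](C)(O[Si](C)(C)C(C)(C)C)[C@@H]2CC1=O
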